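**Assumptions:** The target (2-O-methyldivaricatic acid, a depside) has no stereocentre and is achiral, so there is no enantiomer to control. Divarinol (5-propylresorcinol) is taken as commercially available.

## Retrosynthetic overview
1. The CO2H of the target comes from a late CHO oxidation (Pinnick), so no carboxyl protecting group is needed.
2. The depside ester C–O bond is cut to give the A-ring acid 5 and the B-ring phenol aldehyde 3, acylated at the free 4-OH.
3. Acid 5 comes from the same aldehyde 3 by double O-methylation and Pinnick oxidation.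
4. Aldehyde 3 comes from divarinol 1 by Vilsmeier–Haack formylation.
5. No ring is formed. Both benzene rings are bought as divarinol.

## Route

**Step 1**
Reactants: 1 divarinol (5-propylbenzene-1,3-diol)
Product: 3 2,4-dihydroxy-6-propylbenzaldehyde, via aryl iminium chloride 2 (not isolated)
Conditions: POCl3 (1.5 equiv), DMF, 0 °C to rt; then ice-water, filter and recrystallise
Reagents that add atoms: N,N-dimethylformamide CN(C)C=O; water O
Why: Vilsmeier–Haack formylation attacks the position para to one OH and ortho to the other, as with orcinol and olivetol, and water hydrolyses the iminium salt to the aldehyde.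

**Step 2**
Reactants: 3 2,4-dihydroxy-6-propylbenzaldehyde (about half of the material)
Product: 4 2,4-dimethoxy-6-propylbenzaldehyde
Conditions: MeI (3 equiv), K2CO3 (3 equiv), DMF, rt to 40 °C
Reagents that add atoms: iodomethane CI
Why: Williamson O-alkylation with excess MeI and base in a polar aprotic solvent also methylates the hydrogen-bonded 2-OH, and the aldehyde is inert.

**Step 3**
Reactants: 4 2,4-dimethoxy-6-propylbenzaldehyde
Product: 5 2,4-dimethoxy-6-propylbenzoic acid
Conditions: NaClO2, NaH2PO4, 2-methyl-2-butene (excess), t-BuOH/THF/H2O, rt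
Reagents that add atoms: sodium chlorite [Na+].[O-]Cl=O
Why: Pinnick oxidation converts ArCHO to ArCO2H at about pH 4, and the alkene traps HOCl so the electron-rich ring is not chlorinated.

**Step 4**
Reactants: 5 2,4-dimethoxy-6-propylbenzoic acid; 3 2,4-dihydroxy-6-propylbenzaldehyde
Product: 7 4-formyl-3-hydroxy-5-propylphenyl 2,4-dimethoxy-6-propylbenzoate, via mixed trifluoroacetic anhydride 6 (not isolated)
Conditions: TFAA (4 equiv), toluene, rt, 4–16 h; aqueous work-up
Reagents that add atoms: none
Why: In this TFAA-mediated depside esterification the hindered, electron-rich acid reacts through its mixed anhydride. Only the free 4-OH of 3 is acylated, because the 2-OH is chelated to the CHO, and any aryl trifluoroacetate hydrolyses on work-up.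

**Step 5**
Reactants: 7 4-formyl-3-hydroxy-5-propylphenyl 2,4-dimethoxy-6-propylbenzoate
Product: 8 4-[(2,4-dimethoxy-6-propylbenzoyl)oxy]-2-hydroxy-6-propylbenzoic acid (target)
Conditions: NaClO2, NaH2PO4, 2-methyl-2-butene (large excess), t-BuOH/THF/H2O, 0 °C to rt; extract at pH 3, no heating
Reagents that add atoms: sodium chlorite [Na+].[O-]Cl=O
Why: Pinnick oxidation in a weakly acidic buffer leaves the aryl ester intact, the scavenger suppresses chlorination of the phenol ring, and a cold, base-free work-up avoids depside cleavage and decarboxylation.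

## Compound list
1 | divarinol (5-propylbenzene-1,3-diol) | CCCc1cc(O)cc(O)c1 | starting material
2 | (2,4-dihydroxy-6-propylbenzylidene)dimethyliminium chloride | CCCc1cc(O)cc(O)c1C=[N+](C)C.[Cl-] | intermediate (not isolated)
3 | 2,4-dihydroxy-6-propylbenzaldehyde | CCCc1cc(O)cc(O)c1C=O | intermediate
4 | 2,4-dimethoxy-6-propylbenzaldehyde | CCCc1cc(OC)cc(OC)c1C=O | intermediate
5 | 2,4-dimethoxy-6-propylbenzoic acid | CCCc1cc(OC)cc(OC)c1C(=O)O | intermediate
6 | 2,4-dimethoxy-6-propylbenzoic trifluoroacetic anhydride | CCCc1cc(OC)cc(OC)c1C(=O)OC(=O)C(F)(F)F | intermediate (not isolated)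
7 | 4-formyl-3-hydroxy-5-propylphenyl 2,4-dimethoxy-6-propylbenzoate | CCCc1cc(OC(=O)c2c(CCC)cc(OC)cc2OC)cc(O)c1C=O | intermediate
8 | 4-[(2,4-dimethoxy-6-propylbenzoyl)oxy]-2-hydroxy-6-propylbenzoic acid | CCCc1cc(OC(=O)c2c(CCC)cc(OC)cc2OC)cc(O)c1C(=O)O | target

**Total step count:** 5
**Longest linear sequence:** 5 (1 → 3 → 4 → 5 → 7 → 8)

## Three steps most likely to fail, with fallbacks

**Step 1** (moderate yield, the 2,6-dihydroxy regioisomer, and O-formylation of the free resorcinol). The fallback sets out from 1 and comes back to the route at 4 and then at 3.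
- Compound 1 is bis-methylated (MeI, K2CO3, acetone) to 1,3-dimethoxy-5-propylbenzene F1.
- NBS in MeCN brominates F1 regioselectively to 2-bromo-1,5-dimethoxy-3-propylbenzene F2.
- Br/Li exchange (n-BuLi, THF, −78 °C) gives (2,4-dimethoxy-6-propylphenyl)lithium F3.
- DMF traps F3 as the lithium hemiaminal alkoxide F4, which collapses to 4 on aqueous quench.
- The portion needed for the B ring is fully demethylated (BBr3, CH2Cl2, −78 °C to rt) to give 3.

**Step 4** (slow acylation by the di-ortho-substituted acid, or bis-acylation). The fallback sets out from 5 and comes back at 7.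
- It replaces acid-promoted acylation with base-promoted phenoxide acylation.
- Compound 5 is converted with oxalyl chloride and catalytic DMF in CH2Cl2 into 2,4-dimethoxy-6-propylbenzoyl chloride F5.
- F5 is added to 3 with K2CO3 (1 equiv) in acetone. Only the more acidic, non-chelated 4-OH is deprotonated and acylated.

**Step 5** (ring chlorination of the phenol, or loss of the depside ester during oxidation). The fallback sets out from 1, uses 5 through 6, and comes back at 8. The carboxyl group is installed before the coupling.
- Compound 1 is carboxylated with methyl magnesium carbonate (DMF, 120 °C, Kolbe–Schmitt type) to 2,4-dihydroxy-6-propylbenzoic acid F6.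
- BnBr and KHCO3 in DMF give benzyl 2,4-dihydroxy-6-propylbenzoate F7.
- TFAA/toluene coupling with 5 (via 6) gives the benzyl-protected depside F8.
- Hydrogenolysis (H2, 10% Pd/C, EtOAc, rt) gives 8.

## Further compounds
F1 | step 1 | 1,3-dimethoxy-5-propylbenzene | CCCc1cc(OC)cc(OC)c1
F2 | step 1 | 2-bromo-1,5-dimethoxy-3-propylbenzene | CCCc1cc(OC)cc(OC)c1Br
F3 | step 1 | (2,4-dimethoxy-6-propylphenyl)lithium | CCCc1cc(OC)cc(OC)c1[Li]
F4 | step 1 | lithium (2,4-dimethoxy-6-propylphenyl)(dimethylamino)methanolate | CCCc1cc(OC)cc(OC)c1C([O-])N(C)C.[Li+]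
F5 | step 4 | 2,4-dimethoxy-6-propylbenzoyl chloride | CCCc1cc(OC)cc(OC)c1C(=O)Cl
F6 | step 5 | 2,4-dihydroxy-6-propylbenzoic acid | CCCc1cc(O)cc(O)c1C(=O)O
F7 | step 5 | benzyl 2,4-dihydroxy-6-propylbenzoate | CCCc1cc(O)cc(O)c1C(=O)OCc1ccccc1
F8 | step 5 | benzyl 4-[(2,4-dimethoxy-6-propylbenzoyl)oxy]-2-hydroxy-6-propylbenzoate | CCCc1cc(OC(=O)c2c(CCC)cc(OC)cc2OC)cc(O)c1C(=O)OCc1ccccc1
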